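The readings are calculated on assumed constants.

I decide to read Monday's flask from Sunday's run, not from Saturday's, and I commit to that before anything else is shown.

| flask | substrate | partner | time |
|---|---|---|---|
| Saturday's | 200 mM | 200 mM |  |
| Sunday's | 80.0 mM | 80.0 mM |  |
| Tuesday's | 200 mM | 400 mM |  |
| Monday's | 66.0 mM | 66.0 mM | 7.0 min |

- Saturday's run (time / min: [target] / mM): 1.4: 31.2; 2.8: 45.9; 4.2: 52.8; 5.6: 55.8; 7.0: 58.3
- Sunday's run (time / min: [target] / mM): 1.4: 2.7; 2.8: 3.5; 4.2: 5.4; 5.6: 5.8; 7.0: 7.2
- Tuesday's run (time / min: [target] / mM): 1.4: 85.7; 2.8: 103.1; 4.2: 106.9; 5.6: 106.0; 7.0: 105.4

(scatter of a reading: 0.6 mM)

- how the opening rate goes with [partner] round the charge of the Saturday's run: the exponent of the rate at two percent of substrate gone to target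
- how the opening rate goes with [substrate] round the charge of the Saturday's run: the exponent of the rate at two percent of substrate gone to target (one fixed amount of target, the same in the runs compared)
- target in the Monday's run at 7.0 min, as a share of the substrate charged

- Overall: substrate + partner -> target.
- Constant volume, constant temperature.
- An order is taken over about fifteen percent of the charge, up and down.

1. I put a falling exponential through the first two readings of each strong run, and its opening slope is 31.7 mM min⁻¹ in Saturday's run and 122 mM min⁻¹ in Tuesday's, so doubling the partner gives an exponent of 1.95.

2. Sunday's first reading gives a slope of 1.93 mM min⁻¹, a rough value since that reading carries a scatter of 0.6 mM, and against Saturday's slope it gives a total order of 3.06, which leaves 1.11 for the substrate.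

3. My bench rule follows: with equal charges c and a fixed time, the share turned goes, for as long as it stays small, as c to the total order less one, here 2.06, which I round to the square. I write the share at 7.0 min as (c/c*)², where c* is the reference charge, the equal charge at which this square law reaches the whole substrate. Sunday's last reading gives c* = 267 mM.

4. The border shows in Saturday's run, where the rule says 56.3% and the reading says 29.1%, less than the rule. Monday's charge lies below Sunday's, on the side away from that failure.

5. My figure for Monday's run is 6.13%, uncertain by 8.33% of itself from the one reading.

The forecast gives 1.9 for the partner exponent, on the ground that “Doubling the partner gives about 3.7 times the rate”, then 1.15 for the substrate exponent and 6.4% for Monday's run; its Monday figure differs from mine and comes from its own plateau reckoning.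

The simulation gives 6.81% for Monday's run, with exponents 2.1 for the partner and 1.0 for the substrate, and the forecast stands within its margins.

    substrate + 2 partner → target + partner (4.386 L² mol⁻² min⁻¹)
    target + partner → side product (0.3684 L mol⁻¹ min⁻¹)
    partner → lost reagent (0.07440 min⁻¹)

Monday's share stands 0.68 percentage points above my figure. Reckoned back from that share, c* is 253 mM in Monday's run, against 267 mM from Sunday's. Carried to Saturday's run, with the share taken as growing in proportion to time, the rule with Sunday's c* reaches a quarter of the substrate at 3.11 min, earlier than the 3.60 min the simulation gives for Saturday's run.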